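**Plan**

1. Retrosynthesis (halimane numbering: ring A = C1–C5 + C10, ring B = C5–C10, side chain C11–C16 on C9, C17 on C8, C18 carboxyl and C19 methyl on C4, C20 on C9): take off the C14 acetate, the acetonide and the tert-butyl ester; re-open a temporary C19–S–C6 bridge; cut C5–C10 and C6–C7 in one radical event; then cut C1–C10 (acetylide + lactone), C9–C11 (Michael addition), C13–C16 (MeMgBr) and C3–C4 (enolate propargylation).
2. Enabling feature: C10 lies between the quaternary C9 and C1, so a C10 ketone gives only the C1=C10 vinyl iodide. From its radical, C5=C6 is 6-exo (ring A), and from C6 the aldehyde-derived C7=N is 6-exo (ring B); the two rings share the C5–C10 bond.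
3. Forward: three fragments (dioxolanyl enone C11–C16; lactone C7–C10 with C17 and C20; dihydrothiophene alkyne C1–C6 with C18 and C19) are joined into one chain, which folds into ring A and then ring B in the key step. Sulfur, acetonide and tert-butyl ester are then removed and C14 is acetylated.
4. Stereochemistry: C8 from (S)-4-methyloxolan-2-one; C9 by anti Michael addition next to C8; C14 from (R)-glycerate acetonide; C13 by chelation-controlled methyl addition; C4 by asymmetric phase-transfer alkylation; C5 by the cis ring fusion that the sulfur bridge enforces.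

Key step: step 17

Remark: 4 is taken as a purchasable chiral building block, and in step 7 the catalyst antipode is the one that delivers (3R)-14 (sense assigned by analogy with carbocyclic β-keto esters, to be confirmed on the first batch).

**Route**

Step 1
Reactants: 1 methyl (4R)-2,2-dimethyl-1,3-dioxolane-4-carboxylate
Product: 2 (4R)-N-methoxy-N,2,2-trimethyl-1,3-dioxolane-4-carboxamide
Conditions: MeNH(OMe)·HCl, iPrMgCl, THF, −20 °C
Reagents that add atoms: N,O-dimethylhydroxylamine hydrochloride, CNOC.Cl
Why: Weinreb amide formation, in which the chloromagnesium amide made in the flask attacks the ester at low temperature and leaves the α-alkoxy stereocentre (future C14) untouched.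

Step 2
Reactants: 2 (4R)-N-methoxy-N,2,2-trimethyl-1,3-dioxolane-4-carboxamide
Product: 3 1-[(4R)-2,2-dimethyl-1,3-dioxolan-4-yl]prop-2-en-1-one
Conditions: CH2=CHMgBr, THF, −78 to 0 °C; inverse quench into cold 1 M HCl; used at once
Reagents that add atoms: vinylmagnesium bromide, C=C[Mg]Br
Why: Weinreb ketone synthesis, where the chelated tetrahedral adduct stops at mono-addition and the cold acidic quench keeps the liberated amine from adding to the enone.

Step 3
Reactants: 4 (4S)-4-methyloxolan-2-one
Product: 6 (3S,4S)-3,4-dimethyloxolan-2-one, via lithium enolate 5 (not isolated)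
Conditions: LiN(iPr)2, THF, −78 °C; MeI, −78 to −40 °C
Reagents that add atoms: iodomethane, CI
Why: Lactone enolate alkylation in which iodomethane enters anti to the C4 methyl group; this centre is flattened again in step 4, so its configuration is immaterial.

Step 4
Reactants: 6 (3S,4S)-3,4-dimethyloxolan-2-one; 3 1-[(4R)-2,2-dimethyl-1,3-dioxolan-4-yl]prop-2-en-1-one
Product: 8 (3S,4S)-3-{3-[(4R)-2,2-dimethyl-1,3-dioxolan-4-yl]-3-oxopropyl}-3,4-dimethyloxolan-2-one, via lithium enolate 7 (not isolated)
Conditions: LiN(iPr)2, THF, −78 °C; slow addition of 3, −78 °C; AcOH quench at −78 °C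
Reagents that add atoms: none
Why: Michael addition of the tetrasubstituted lithium enolate to the vinyl ketone, in which the acceptor approaches the face opposite the adjacent methyl group (C17) and so sets the quaternary C9 with C20 cis to C17; the cold quench keeps the α-alkoxy ketone from epimerising.

Step 5
Reactants: 8 (3S,4S)-3-{3-[(4R)-2,2-dimethyl-1,3-dioxolan-4-yl]-3-oxopropyl}-3,4-dimethyloxolan-2-one
Product: 9 (3S,4S)-3-{(3S)-3-[(4R)-2,2-dimethyl-1,3-dioxolan-4-yl]-3-hydroxybutyl}-3,4-dimethyloxolan-2-one
Conditions: MeMgBr, CH2Cl2/Et2O, −78 °C; NH4Cl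
Reagents that add atoms: methylmagnesium bromide, C[Mg]Br
Why: Chelation-controlled Grignard addition (Cram chelate), where magnesium bridges the ketone and the α-oxygen of the dioxolane and methyl attacks from the side of the α-hydrogen to give the 13S tertiary alcohol; the hindered lactone does not react at −78 °C.

Step 6
Reactants: 10 methyl sulfanylacetate; 11 tert-butyl prop-2-enoate
Product: 13 tert-butyl 4-oxothiolane-3-carboxylate, via thioether diester 12 (not isolated)
Conditions: piperidine (cat.), THF, rt; then NaH, THF, 0 °C to rt; AcOH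
Reagents that add atoms: none
Why: Thia-Michael addition followed by Dieckmann condensation, where only the enolate next to the tert-butyl ester can close onto the methyl ester, so a single β-keto ester regioisomer should form.

Step 7
Reactants: 13 tert-butyl 4-oxothiolane-3-carboxylate
Product: 14 tert-butyl (3R)-4-oxo-3-(prop-2-yn-1-yl)thiolane-3-carboxylate
Conditions: propargyl bromide, N-spiro binaphthyl quaternary ammonium bromide bearing 3,4,5-trifluorophenyl groups (1 mol %), sat. aq. K2CO3, toluene, −20 °C
Reagents that add atoms: 3-bromoprop-1-yne, C#CCBr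
Why: Asymmetric phase-transfer alkylation of a cyclic β-keto ester, where the chiral ammonium enolate ion pair exposes one face to the bromide and sets the quaternary C4.

Step 8
Reactants: 14 tert-butyl (3R)-4-oxo-3-(prop-2-yn-1-yl)thiolane-3-carboxylate
Product: 15 tert-butyl (3R)-4-hydroxy-3-(prop-2-yn-1-yl)thiolane-3-carboxylate (either carbinol epimer)
Conditions: NaBH4, MeOH, 0 °C
Reagents that add atoms: none
Why: Borohydride reduction of the ketone; the new carbinol centre is removed in step 9, so both epimers serve.

Step 9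
Reactants: 15 tert-butyl (3R)-4-hydroxy-3-(prop-2-yn-1-yl)thiolane-3-carboxylate
Product: 16 tert-butyl (3R)-3-(prop-2-yn-1-yl)-2,3-dihydrothiophene-3-carboxylate
Conditions: Burgess reagent, benzene, 60 °C
Reagents that add atoms: none
Why: Burgess dehydration (syn elimination of the sulfamate ester), in which the only β-hydrogens sit on the sulfur-bearing CH2 because C4 is quaternary, so the vinyl sulfide C5=C6 forms regiospecifically.

Step 10
Reactants: 9 (3S,4S)-3-{(3S)-3-[(4R)-2,2-dimethyl-1,3-dioxolan-4-yl]-3-hydroxybutyl}-3,4-dimethyloxolan-2-one; 16 tert-butyl (3R)-3-(prop-2-yn-1-yl)-2,3-dihydrothiophene-3-carboxylate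
Product: 18 hydroxy ynone (C7 primary alcohol; C10 ketone conjugated to the C1≡C2 alkyne), via lithium acetylide 17 (not isolated)
Conditions: 16 (2.3 equiv), n-BuLi (2.2 equiv), THF, −78 °C; then 9, −78 to −30 °C; NH4Cl
Reagents that add atoms: none
Why: Acetylide addition to a lactone that has no α-hydrogen, where the lithium lactolate stops at mono-addition and opens on work-up; the first equivalent of acetylide is spent on the tertiary hydroxyl and is recovered as 16.

Step 11
Reactants: 18 hydroxy ynone
Product: 19 tert-butyldimethylsilyl ether of 18 at the C7 oxygen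
Conditions: TBSCl, imidazole, CH2Cl2, 0 °C
Reagents that add atoms: tert-butyldimethylsilyl chloride, CC(C)(C)[Si](C)(C)Cl
Why: Silylation of the primary alcohol only (the tertiary one is too hindered), which also fixes the open ynone form against lactol closure.

Step 12
Reactants: 19 silyl ether ynone
Product: 20 saturated C10 ketone (C1 and C2 now CH2)
Conditions: [(Ph3P)CuH]6, benzene, degassed H2O (5 equiv), rt
Reagents that add atoms: none
Why: Copper hydride conjugate reduction run twice (ynone to enone to ketone); 1,4-hydride delivery spares the isolated vinyl sulfide, the ester and the ketone carbonyl.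

Step 13
Reactants: 20 saturated C10 ketone
Product: 22 C10 vinyl iodide with C1=C10 double bond and C7 silyl ether (E/Z mixture), via hydrazone 21 (not isolated)
Conditions: N2H4·H2O, Et3N, EtOH, 70 °C; evaporate; I2 added slowly, tetramethylguanidine, THF, 0 °C
Reagents that add atoms: hydrazine hydrate, NN.O (its nitrogen stays only in 21); iodine, II
Why: Barton vinyl iodide synthesis, where the oxidised hydrazone loses a proton from C1, the only α-carbon with hydrogen because C9 is quaternary; iodine is kept limiting so that the dihydrothiophene never meets an excess.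

Step 14
Reactants: 22 C10 vinyl iodide with C7 silyl ether
Product: 23 vinyl iodide alcohol (C7–OH)
Conditions: HF·pyridine, pyridine, THF, 0 °C to rt
Reagents that add atoms: none
Why: Fluoride cleavage of the primary silyl ether under buffered conditions that leave acetonide, tert-butyl ester, vinyl iodide and vinyl sulfide alone.

Step 15
Reactants: 23 vinyl iodide alcohol
Product: 24 vinyl iodide aldehyde (C7 = CHO)
Conditions: SO3·pyridine, DMSO, iPr2NEt, CH2Cl2, 0 °C
Reagents that add atoms: none
Why: Parikh–Doering oxidation, in which activated DMSO oxidises the primary alcohol without touching the sulfide or the tertiary alcohol and without epimerising C8.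

Step 16
Reactants: 24 vinyl iodide aldehyde
Product: 25 N-(2-phenylaziridin-1-yl)imine of 24
Conditions: 1-amino-2-phenylaziridine, CH2Cl2, molecular sieves, 0 °C
Reagents that add atoms: 1-amino-2-phenylaziridine, NN1CC1c1ccccc1
Why: Hydrazone-type condensation of the aldehyde with the N-aminoaziridine installs the C=N radical acceptor that later leaves as styrene and N2.

Step 17
Reactants: 25 N-(2-phenylaziridin-1-yl)imine
Product: 26 tricyclic sulfide (rings A and B closed; C19–S–C6 bridge; tert-butyl ester; acetonide)
Conditions: Bu3SnH (1.5 equiv, syringe pump), AIBN (cat.), benzene (0.01 M), 80 °C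
Reagents that add atoms: none
Why: Bu3Sn• abstracts iodine from 25; the σ-vinyl radical at C10 attacks C5 of the dihydrothiophene double bond, the α-thio radical so formed at C6 adds to the imine carbon C7, and the aminyl radical fragments with loss of styrene and N2 to a C7 radical that is reduced by Bu3SnH, so C7 ends as CH2. The closest known reaction types are tin hydride vinyl-radical cyclisation cascades and radical cyclisation onto N-aziridinylimines. Ring A closes 6-exo-trig with the C1=C10 alkene kept inside the ring, and ring B closes 6-exo-trig onto C=N. C5 is the only lasting new stereocentre (C6 is erased in step 18): because C5=C6 sits in the five-membered ring that already holds C4, the six-membered ring can only fuse cis, so C10 bonds to the face carrying the C3 tether, H5 lands cis to the ester and C6 cis to C19, as in the target. The step needs 6-exo rather than 7-endo attack and no hydrogen shift: sulfur stabilises the radical at C6, the quaternary C4 and C13 leave no hydrogen in reach of a 1,5-shift, and C9 being quaternary puts the radical only on C10. It also needs ring B to close before chain transfer, which slow addition of Bu3SnH and the irreversible fragmentation of the C=N adduct secure; C4, C8, C9, C13 and C14 are untouched.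

Step 18
Reactants: 26 tricyclic sulfide
Product: 27 tert-butyl ester acetonide of the halim-1(10)-ene core (C13 hydroxyl free)
Conditions: Raney Ni (W-2, deactivated in acetone), EtOH, rt to 50 °C
Reagents that add atoms: none
Why: Raney nickel desulfurisation hydrogenolyses both C–S bonds, which turns C19 into the C4 methyl group and C6 into CH2; the trisubstituted C1=C10 alkene, shielded by the quaternary C9, should survive the deactivated catalyst.

Step 19
Reactants: 27 tert-butyl ester acetonide
Product: 28 triol acid (13,14,15-trihydroxy C4 acid)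
Conditions: CF3CO2H/CH2Cl2/H2O (20:75:5), 0 °C, short reaction time
Reagents that add atoms: none
Why: Acidolysis, in which the tert-butyl ester leaves as 2-methylpropene and the acetonide is hydrolysed in the same operation; cold, brief exposure is chosen to avoid acid-induced migration of the C1=C10 alkene.

Step 20
Reactants: 28 triol acid
Product: 30 target acid CNP0164901.1 (C14 acetate; C13 and C15 hydroxyls free), via cyclic orthoester 29 (not isolated)
Conditions: MeC(OMe)3, PPTS (cat.), CH2Cl2/THF, rt; then 80% aq. AcOH, 0 °C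
Reagents that add atoms: trimethyl orthoacetate, CC(OC)(OC)OC; water, O
Why: Orthoester-mediated regioselective monoacylation of a terminal 1,2-diol, where the 14,15-diol forms a five-membered cyclic orthoester whose acid hydrolysis opens through the hemiorthoester to the secondary (C14) acetate and the free primary alcohol; the tertiary C13 hydroxyl and the hindered acid should not take part, and the acidic work-up avoids base-induced acetyl migration to C15.

**Compound list**

1 | methyl (4R)-2,2-dimethyl-1,3-dioxolane-4-carboxylate | CC1(C)O[C@H](CO1)C(=O)OC | starting material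
2 | (4R)-N-methoxy-N,2,2-trimethyl-1,3-dioxolane-4-carboxamide | CC1(C)O[C@H](CO1)C(=O)N(C)OC | intermediate
3 | 1-[(4R)-2,2-dimethyl-1,3-dioxolan-4-yl]prop-2-en-1-one | CC1(C)O[C@H](CO1)C(=O)C=C | intermediate
4 | (4S)-4-methyloxolan-2-one | C[C@@H]1COC(=O)C1 | starting material
5 | lithium enolate of 4 | C[C@@H]1COC(O[Li])=C1 | intermediate (not isolated)
6 | (3S,4S)-3,4-dimethyloxolan-2-one | C[C@@H]1C(=O)OC[C@H]1C | intermediate
7 | lithium enolate of 6 | CC1=C(O[Li])OC[C@H]1C | intermediate (not isolated)
8 | (3S,4S)-3-{3-[(4R)-2,2-dimethyl-1,3-dioxolan-4-yl]-3-oxopropyl}-3,4-dimethyloxolan-2-one | CC1(C)O[C@H](CO1)C(=O)CC[C@]2(C)C(=O)OC[C@H]2C | intermediate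
9 | (3S,4S)-3-{(3S)-3-[(4R)-2,2-dimethyl-1,3-dioxolan-4-yl]-3-hydroxybutyl}-3,4-dimethyloxolan-2-one | CC1(C)O[C@H](CO1)[C@@](C)(O)CC[C@]2(C)C(=O)OC[C@H]2C | intermediate
10 | methyl sulfanylacetate | COC(=O)CS | starting material
11 | tert-butyl prop-2-enoate | C=CC(=O)OC(C)(C)C | starting material
12 | methyl {[3-(tert-butoxy)-3-oxopropyl]sulfanyl}acetate | COC(=O)CSCCC(=O)OC(C)(C)C | intermediate (not isolated)
13 | tert-butyl 4-oxothiolane-3-carboxylate | O=C1CSCC1C(=O)OC(C)(C)C | intermediate
14 | tert-butyl (3R)-4-oxo-3-(prop-2-yn-1-yl)thiolane-3-carboxylate | C#CC[C@@]1(C(=O)OC(C)(C)C)CSCC1=O | intermediate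
15 | tert-butyl (3R)-4-hydroxy-3-(prop-2-yn-1-yl)thiolane-3-carboxylate (either carbinol epimer) | C#CC[C@@]1(C(=O)OC(C)(C)C)CSCC1O | intermediate
16 | tert-butyl (3R)-3-(prop-2-yn-1-yl)-2,3-dihydrothiophene-3-carboxylate | C#CC[C@@]1(C(=O)OC(C)(C)C)CSC=C1 | intermediate
17 | lithium acetylide of 16 | [Li]C#CC[C@@]1(C(=O)OC(C)(C)C)CSC=C1 | intermediate (not isolated)
18 | hydroxy ynone (C7–OH, C10 ketone, C1≡C2) | CC1(C)O[C@H](CO1)[C@@](C)(O)CC[C@](C)(C(=O)C#CC[C@@]2(C(=O)OC(C)(C)C)CSC=C2)[C@H](C)CO | intermediate
19 | C7 tert-butyldimethylsilyl ether of 18 | CC1(C)O[C@H](CO1)[C@@](C)(O)CC[C@](C)(C(=O)C#CC[C@@]2(C(=O)OC(C)(C)C)CSC=C2)[C@H](C)CO[Si](C)(C)C(C)(C)C | intermediate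
20 | saturated C10 ketone | CC1(C)O[C@H](CO1)[C@@](C)(O)CC[C@](C)(C(=O)CCC[C@@]2(C(=O)OC(C)(C)C)CSC=C2)[C@H](C)CO[Si](C)(C)C(C)(C)C | intermediate
21 | hydrazone of 20 | CC1(C)O[C@H](CO1)[C@@](C)(O)CC[C@](C)(C(=NN)CCC[C@@]2(C(=O)OC(C)(C)C)CSC=C2)[C@H](C)CO[Si](C)(C)C(C)(C)C | intermediate (not isolated)
22 | C10 vinyl iodide (C1=C10, E/Z mixture) with C7 silyl ether | CC1(C)O[C@H](CO1)[C@@](C)(O)CC[C@](C)(C(I)=CCC[C@@]2(C(=O)OC(C)(C)C)CSC=C2)[C@H](C)CO[Si](C)(C)C(C)(C)C | intermediate
23 | vinyl iodide alcohol (C7–OH) | CC1(C)O[C@H](CO1)[C@@](C)(O)CC[C@](C)(C(I)=CCC[C@@]2(C(=O)OC(C)(C)C)CSC=C2)[C@H](C)CO | intermediate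
24 | vinyl iodide aldehyde (C7 = CHO) | CC1(C)O[C@H](CO1)[C@@](C)(O)CC[C@](C)(C(I)=CCC[C@@]2(C(=O)OC(C)(C)C)CSC=C2)[C@H](C)C=O | intermediate
25 | N-(2-phenylaziridin-1-yl)imine of 24 | CC1(C)O[C@H](CO1)[C@@](C)(O)CC[C@](C)(C(I)=CCC[C@@]2(C(=O)OC(C)(C)C)CSC=C2)[C@H](C)C=NN3CC3c4ccccc4 | intermediate
26 | tricyclic sulfide (rings A and B closed, C19–S–C6 bridge) | CC1(C)O[C@H](CO1)[C@@](C)(O)CC[C@]2(C)C3=CCC[C@](CS4)(C(=O)OC(C)(C)C)[C@H]3C4C[C@H]2C | intermediate
27 | tert-butyl ester acetonide of the halim-1(10)-ene core | CC1(C)O[C@H](CO1)[C@@](C)(O)CC[C@]2(C)C3=CCC[C@](C)(C(=O)OC(C)(C)C)[C@H]3CC[C@H]2C | intermediate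
28 | triol acid | O[C@H](CO)[C@@](C)(O)CC[C@]1(C)C2=CCC[C@](C)(C(=O)O)[C@H]2CC[C@H]1C | intermediate
29 | 14,15-cyclic methyl orthoacetate of 28 | COC1(C)O[C@H](CO1)[C@@](C)(O)CC[C@]2(C)C3=CCC[C@](C)(C(=O)O)[C@H]3CC[C@H]2C | intermediate (not isolated)
30 | CNP0164901.1 (C14 acetate of the 13,14,15-triol of the halim-1(10)-ene C4 acid) | CC(=O)O[C@H](CO)[C@@](C)(O)CC[C@]1(C)C2=CCC[C@](C)(C(=O)O)[C@H]2CC[C@H]1C | target

**Step count and risks**

Total step count: 20. Longest linear sequence: 15 steps (steps 6–9, then 10–20; steps 1, 2, 4, 5, then 10–20 is equally long).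

Step 13. What may go wrong: electrophilic iodination of the electron-rich dihydrothiophene double bond competing with oxidation of the hindered hydrazone. Fallback, setting out from 20 and returning at 22: 20 is converted with KN(SiMe3)2 and PhN(SO2CF3)2 (THF, −78 °C) into the enol triflate F1. Pd(PPh3)4-catalysed coupling with Me3SnSnMe3 and LiCl (THF, 60 °C) gives the alkenylstannane F2. Iododestannylation with one equivalent of I2 in CH2Cl2 at −78 °C, which is far faster than attack on a vinyl sulfide, gives 22.

Step 17. What may go wrong: reduction of the stabilised C6 radical before it closes ring B, or thermal loss of the aziridinylimine before the chain propagates. Fallback, setting out from 23 and returning at 27 (ring B closed by a polar step): 23 with Bu3SnH/AIBN undergoes only the first 6-exo closure and gives the bicyclic alcohol F3. I2/PPh3/imidazole converts it into the primary iodide F4, and NaIO4 (MeOH/H2O, 0 °C) gives the sulfoxide F5. LiN(iPr)2 (THF, −78 to 0 °C) closes ring B by intramolecular alkylation of the α-sulfinyl carbanion at C6 to give the tricyclic sulfoxide F6. Raney Ni removes sulfur and oxygen together and gives 27.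

Step 4. What may go wrong: proton transfer from the α-alkoxy position of the enone or of the product to the basic lactone enolate (epimerisation at C14, opening of the dioxolane), together with 1,2-addition and oligomerisation of the vinyl ketone. Fallback, setting out from 6 and returning at 8 (base-free Mukaiyama–Michael addition): 6 is converted with LiN(iPr)2 and TBSCl into the silyl ketene acetal F7. F7 adds to 3 under catalytic (CF3SO2)2NH in CH2Cl2 at −78 °C to give the silyl enol ether F8. Mild aqueous acid hydrolyses F8 to 8.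

Further compounds
F1 | step 13 | enol triflate of 20 (C10–OSO2CF3, C1=C10) | CC1(C)O[C@H](CO1)[C@@](C)(O)CC[C@](C)(C(OS(=O)(=O)C(F)(F)F)=CCC[C@@]2(C(=O)OC(C)(C)C)CSC=C2)[C@H](C)CO[Si](C)(C)C(C)(C)C
F2 | step 13 | C10 trimethylstannyl alkene | CC1(C)O[C@H](CO1)[C@@](C)(O)CC[C@](C)(C([Sn](C)(C)C)=CCC[C@@]2(C(=O)OC(C)(C)C)CSC=C2)[C@H](C)CO[Si](C)(C)C(C)(C)C
F3 | step 17 | bicyclic alcohol (ring A closed on the thiolane, C7–OH) | CC1(C)O[C@H](CO1)[C@@](C)(O)CC[C@](C)(C2=CCC[C@](CS3)(C(=O)OC(C)(C)C)[C@H]2C3)[C@H](C)CO
F4 | step 17 | primary iodide of F3 (C7–I) | CC1(C)O[C@H](CO1)[C@@](C)(O)CC[C@](C)(C2=CCC[C@](CS3)(C(=O)OC(C)(C)C)[C@H]2C3)[C@H](C)CI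
F5 | step 17 | sulfoxide of F4 | CC1(C)O[C@H](CO1)[C@@](C)(O)CC[C@](C)(C2=CCC[C@](CS3=O)(C(=O)OC(C)(C)C)[C@H]2C3)[C@H](C)CI
F6 | step 17 | tricyclic sulfoxide (ring B closed) | CC1(C)O[C@H](CO1)[C@@](C)(O)CC[C@]2(C)C3=CCC[C@](CS4=O)(C(=O)OC(C)(C)C)[C@H]3C4C[C@H]2C
F7 | step 4 | tert-butyldimethylsilyl ketene acetal of 6 | CC1=C(O[Si](C)(C)C(C)(C)C)OC[C@H]1C
F8 | step 4 | tert-butyldimethylsilyl enol ether of 8 | CC1(C)O[C@H](CO1)C(O[Si](C)(C)C(C)(C)C)=CC[C@]2(C)C(=O)OC[C@H]2C
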